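C1 is the carbonyl between C2 and C6; C2 carries OH, C3 the heptadecyl chain, C4 is the second carbonyl, C5 carries OMe and C6 carries H.
Retrosynthesis: the O–tert-butyl bond masking the C2 hydroxyl is cut first; the quinone ring is then cut at C4–C5 and C6–H and re-closed at C1–C4 to a 4-hydroxy-4-(methoxyethynyl)cyclobutenone; C1–C6 (acetylide addition) and the C3–chain bond (Grignard addition to a squarate) follow.
Enabling feature: ring atoms C1–C4 carry O, O, alkyl, O in a row and are the four-membered ring of squaric acid, while C5(OMe)–C6(H) is a methoxyacetylene unit, so the single ring of the target can arise by thermal expansion of a squarate-derived cyclobutenone.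
Forward order: heptadecyl chain onto the four-membered ring, carbonyl transposition, attachment of the two-carbon unit, expansion of the four-membered ring to the six-membered quinone, removal of tert-butyl.
Stereochemistry: the target has no stereocenter; the two carbinol carbons formed on the way are racemic and both end as sp2 carbons.
Key step: step 7

Assumption: the side chain of the SMILES is read as unbranched heptadecyl (seventeen carbons outside the ring), and di-tert-butyl squarate is prepared from squaric acid although it can also be bought.

Step 1
Reactants: 1 squaric acid (3,4-dihydroxycyclobut-3-ene-1,2-dione)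
Product: 2 disilver squarate (Ag2C4O4)
Conditions: AgNO3 (2 equiv), H2O, rt, dark; filter, dry in vacuo
Reagents that add atoms: silver nitrate (AgNO3), [Ag+].[O-][N+](=O)[O-]
Why: Salt metathesis in water: squaric acid is a strong diacid and its disilver salt is insoluble, so it should precipitate on mixing and be collected dry for the alkylation.

Step 2
Reactants: 2 disilver squarate
Product: 3 di-tert-butyl squarate (3,4-di-tert-butoxycyclobut-3-ene-1,2-dione)
Conditions: t-BuCl (excess), Et2O, rt, dark
Reagents that add atoms: tert-butyl chloride, CC(C)(C)Cl
Why: Silver-assisted SN1 O-alkylation of the squarate dianion, driven by precipitation of AgCl and run without added acid or base so that the acid-labile diester survives; this is the established preparation of this compound.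

Step 3
Reactants: 4 1-bromoheptadecane; 3 di-tert-butyl squarate
Product: 6 racemic 2,3-di-tert-butoxy-4-heptadecyl-4-hydroxycyclobut-2-en-1-one, via heptadecylmagnesium bromide 5 (not isolated)
Conditions: Mg, THF, 50 °C; then 3, THF, −78 °C; sat. aq NH4Cl
Reagents that add atoms: none
Why: Grignard formation and 1,2-addition to one of the two equivalent squarate carbonyls; the carbonyl left in the adduct is a vinylogous ester and should resist a second addition at −78 °C, and the new carbinol carbon is racemic and ceases to be a stereocenter in step 4.

Step 4
Reactants: 6 racemic 2,3-di-tert-butoxy-4-heptadecyl-4-hydroxycyclobut-2-en-1-one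
Product: 8 3-tert-butoxy-4-heptadecylcyclobut-3-ene-1,2-dione, via trifluoroacetate ester 7 (not isolated)
Conditions: (CF3CO)2O, pyridine, Et2O, −78 to 0 °C; then H2O
Reagents that add atoms: water, O
Why: Trifluoroacetylation of the tertiary alcohol and ionisation should give a tert-butoxy-stabilised cyclobutenyl cation that water captures at the distal tert-butoxy carbon, and collapse of the hemiketal with loss of tert-butanol completes the known 1,3-carbonyl transposition of squarate adducts, pyridine buffering the acid so that the second tert-butyl ether is kept.

Step 5
Reactants: 9 chloroacetaldehyde dimethyl acetal (2-chloro-1,1-dimethoxyethane)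
Product: 11 methoxyacetylene (methoxyethyne), via sodium methoxyacetylide 10 (not isolated)
Conditions: NaNH2 (3 equiv), liq. NH3, −33 °C; evaporate NH3; cold aq NaCl, −20 °C; distil into cold THF
Reagents that add atoms: none
Why: Double base-induced elimination (HCl, then methanol) and deprotonation by NaNH2 is the classical route to 1-alkoxyalkynes, and isolating the low-boiling alkyne gives a reagent free of amine and alkoxide, both of which would otherwise attack the vinylogous tert-butyl ester of 8 in step 6.

Step 6
Reactants: 11 methoxyacetylene; 8 3-tert-butoxy-4-heptadecylcyclobut-3-ene-1,2-dione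
Product: 13 racemic 3-tert-butoxy-2-heptadecyl-4-hydroxy-4-(methoxyethynyl)cyclobut-2-en-1-one, via lithium methoxyacetylide 12 (not isolated)
Conditions: n-BuLi (0.95 equiv to 11), THF, −78 °C; then 8, −78 °C; sat. aq NH4Cl, −78 °C; used crude
Reagents that add atoms: none
Why: Deprotonation gives the lithium acetylide, which should add 1,2 to the ketone-like carbonyl next to the tert-butoxy-bearing carbon because the other carbonyl is deactivated as a vinylogous ester (the established regiochemistry for 3-alkoxy-4-alkylcyclobutenediones); the carbinol carbon is racemic, and the cold near-neutral quench and immediate use should avoid a Meyer–Schuster-type rearrangement of the ynol ether carbinol.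

Step 7
Reactants: 13 racemic 3-tert-butoxy-2-heptadecyl-4-hydroxy-4-(methoxyethynyl)cyclobut-2-en-1-one
Product: 16 2-tert-butoxy-3-heptadecyl-5-methoxy-1,4-benzoquinone, via enynyl ketene 14 (not isolated), via ring diradical 15 (not isolated)
Conditions: toluene (0.01 M, degassed), 110 °C, argon
Reagents that add atoms: none
Why: On heating, the cyclobutenone should open by a conrotatory 4π electrocyclic cleavage of the bond between the carbinol carbon (future C1) and the ring carbonyl (future C4), the hydroxyl turning outward so that in ketene 14 the alkyne lies cis to the ketene. The ketene carbon C4 then bonds to the methoxy-bearing alkyne carbon C5 in a 6-endo-dig closure, the ketene counterpart of a Myers–Saito cyclisation, to give diradical 15 (sigma radical at C6, phenoxyl radical on the C4 oxygen), and transfer of the hydroxyl hydrogen to C6 completes the quinone. The closest known reaction type is the Moore rearrangement of 4-alkynyl-4-hydroxycyclobutenones, including 3-tert-butoxy members used as masked hydroxyquinones. No stereocenter is formed, since the racemic carbinol carbon becomes the C1 carbonyl. The step needs closure onto C5 (six-membered ring) and not onto C6 (5-exo-dig closure to a methoxymethylene-cyclopentenedione); the substrate offers for this a free hydroxyl as hydrogen donor, the variant for which quinone formation is best established, a small terminus group that is neither aryl, acyl nor silyl, and a dilute non-polar medium that disfavours the charge-separated five-ring path, whereas the donor oxygen on C5 is the one element that pulls the other way. Because the ynol ether is a methyl ether it cannot lose an alkene by a retro-ene reaction as higher alkyl ynol ethers do on heating, and the electron-rich tert-butoxy substituent should let the ring open already in boiling toluene.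

Step 8
Reactants: 16 2-tert-butoxy-3-heptadecyl-5-methoxy-1,4-benzoquinone
Product: 17 Irisoquin-B (3-heptadecyl-2-hydroxy-5-methoxy-1,4-benzoquinone)
Conditions: CF3CO2H, CH2Cl2, 0 °C to rt
Reagents that add atoms: none
Why: Acidolysis of the tert-butyl vinylogous ester by E1 loss of the tert-butyl cation as isobutene, as in tert-butyl ester cleavage; the methyl vinylogous ester cannot ionise in this way and should survive anhydrous CF3CO2H.

Compound list
1 | squaric acid (3,4-dihydroxycyclobut-3-ene-1,2-dione) | O=C1C(O)=C(O)C1=O | starting material
2 | disilver squarate (Ag2C4O4) | [Ag+].[Ag+].[O-]C1=C([O-])C(=O)C1=O | intermediate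
3 | di-tert-butyl squarate (3,4-di-tert-butoxycyclobut-3-ene-1,2-dione) | CC(C)(C)OC1=C(OC(C)(C)C)C(=O)C1=O | intermediate
4 | 1-bromoheptadecane | CCCCCCCCCCCCCCCCCBr | starting material
5 | heptadecylmagnesium bromide | CCCCCCCCCCCCCCCCC[Mg]Br | intermediate (not isolated)
6 | 2,3-di-tert-butoxy-4-heptadecyl-4-hydroxycyclobut-2-en-1-one, racemic | CCCCCCCCCCCCCCCCCC1(O)C(OC(C)(C)C)=C(OC(C)(C)C)C1=O | intermediate
7 | 2,3-di-tert-butoxy-1-heptadecyl-4-oxocyclobut-2-en-1-yl trifluoroacetate, racemic | CCCCCCCCCCCCCCCCCC1(OC(=O)C(F)(F)F)C(OC(C)(C)C)=C(OC(C)(C)C)C1=O | intermediate (not isolated)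
8 | 3-tert-butoxy-4-heptadecylcyclobut-3-ene-1,2-dione | CCCCCCCCCCCCCCCCCC1=C(OC(C)(C)C)C(=O)C1=O | intermediate
9 | chloroacetaldehyde dimethyl acetal (2-chloro-1,1-dimethoxyethane) | COC(CCl)OC | starting material
10 | sodium methoxyacetylide | [Na]C#COC | intermediate (not isolated)
11 | methoxyacetylene (methoxyethyne) | C#COC | intermediate
12 | lithium methoxyacetylide | [Li]C#COC | intermediate (not isolated)
13 | 3-tert-butoxy-2-heptadecyl-4-hydroxy-4-(methoxyethynyl)cyclobut-2-en-1-one, racemic | CCCCCCCCCCCCCCCCCC1=C(OC(C)(C)C)C(O)(C#COC)C1=O | intermediate
14 | (3Z)-3-tert-butoxy-2-heptadecyl-4-hydroxy-6-methoxyhexa-1,3-dien-5-yn-1-one (enynyl ketene, hydroxyl trans to the ketene-bearing carbon) | O=C=C(CCCCCCCCCCCCCCCCC)/C(OC(C)(C)C)=C(/O)C#COC | intermediate (not isolated)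
15 | 3-tert-butoxy-2-heptadecyl-4-hydroxy-6-methoxyphenoxyl-5-yl diradical | CCCCCCCCCCCCCCCCCC1=C(OC(C)(C)C)C(O)=[C]C(OC)=C1[O] | intermediate (not isolated)
16 | 2-tert-butoxy-3-heptadecyl-5-methoxy-1,4-benzoquinone | CCCCCCCCCCCCCCCCCC1=C(OC(C)(C)C)C(=O)C=C(OC)C1=O | intermediate
17 | Irisoquin-B (3-heptadecyl-2-hydroxy-5-methoxy-1,4-benzoquinone) | CCCCCCCCCCCCCCCCCC1=C(O)C(=O)C=C(OC)C1=O | target

Total steps: 8. Longest linear sequence: 7 steps (1, 2, 3, 4, 6, 7, 8, from squaric acid); step 5 is a one-step side branch that joins at step 6.

Steps most likely to fail

Step 7. The ketene carbon may bond to the proximal alkyne carbon instead of C5, because the oxygen on the alkyne terminus stabilises the exocyclic radical or cation that five-membered closure creates; material would then drain into a cyclopentenedione. The fallback sets out from 13 and keeps the same ring-opening and the same C4–C5 bond formation. The triple bond would be semihydrogenated (H2, Pd/CaCO3 poisoned with Pb(OAc)2, quinoline, EtOAc) to 3-tert-butoxy-2-heptadecyl-4-hydroxy-4-[(Z)-2-methoxyethenyl]cyclobut-2-en-1-one F1. Heating F1 in toluene should open the four-membered ring as before, and the resulting dienyl ketene can only close by a 6π electrocyclisation between C4 and C5; the sp-hybridised ketene carbon has no inward substituent, so the (Z)-methoxy group should be tolerated. Tautomerisation would give 2-tert-butoxy-3-heptadecyl-5-methoxybenzene-1,4-diol F2, and oxidation with Ag2O in Et2O returns to the route at 16.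

Step 4. The second tert-butyl group may be lost as isobutene during the acid-generating ionisation, leaving the free vinylogous acid instead of 8. The fallback sets out from 6 and makes this cleavage deliberate. CF3CO2H in CH2Cl2 would remove both tert-butyl groups and effect the transposition, giving 3-heptadecyl-4-hydroxycyclobut-3-ene-1,2-dione F3. Ag2O in MeCN would convert this strong acid into silver 2-heptadecyl-3,4-dioxocyclobut-1-en-1-olate F4. O-Alkylation of F4 with tert-butyl chloride in Et2O, the chemistry of step 2, returns to the route at 8; both oxygen termini of the delocalised anion lead to the same product.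

Step 2. On the heterogeneous silver salt, elimination of tert-butyl chloride to isobutene may outpace O-alkylation, and the acid set free would then degrade the diester. The fallback sets out from 1 and reverses the polarity of the squarate. Oxalyl chloride with catalytic DMF in CH2Cl2 would give 3,4-dichlorocyclobut-3-ene-1,2-dione F5. Addition–elimination of LiOC(CH3)3 (2 equiv, THF, −78 °C) at this vinylogous acid chloride returns to the route at 3, bypassing 2.

Further compounds
F1 | step 7 | 3-tert-butoxy-2-heptadecyl-4-hydroxy-4-[(Z)-2-methoxyethenyl]cyclobut-2-en-1-one, racemic | CCCCCCCCCCCCCCCCCC1=C(OC(C)(C)C)C(O)(/C=C\OC)C1=O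
F2 | step 7 | 2-tert-butoxy-3-heptadecyl-5-methoxybenzene-1,4-diol | CCCCCCCCCCCCCCCCCc1c(OC(C)(C)C)c(O)cc(OC)c1O
F3 | step 4 | 3-heptadecyl-4-hydroxycyclobut-3-ene-1,2-dione | CCCCCCCCCCCCCCCCCC1=C(O)C(=O)C1=O
F4 | step 4 | silver 2-heptadecyl-3,4-dioxocyclobut-1-en-1-olate | [Ag+].CCCCCCCCCCCCCCCCCC1=C([O-])C(=O)C1=O
F5 | step 2 | 3,4-dichlorocyclobut-3-ene-1,2-dione | ClC1=C(Cl)C(=O)C1=O
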